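**Assumptions (one line each):** The acyl chain in the SMILES is 30 carbons including the carbonyl, so the target is 4-hydroxyphenethyl (tyrosyl) triacontanoate, C38H68O3. It has no stereocenters, so there is no enantiomer issue.

**Retrosynthesis**
1. Disconnect the benzyl ether (phenol protecting group) to give the protected ester, benzyl 4-hydroxyphenethyl triacontanoate equivalent **3**.
2. Disconnect the ester C(O)–O bond to give triacontanoic acid (**1**) and 2-(4-benzyloxyphenyl)ethanol (**2**).
3. The benzyl group removes any phenol versus primary-alcohol selectivity problem.
4. No rings are formed, because the benzene ring comes from commercial **2**.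

**Route**

Step 1
Reactants: **1** triacontanoic acid (melissic acid); **2** 2-[4-(benzyloxy)phenyl]ethan-1-ol
Product: **3** 4-(benzyloxy)phenethyl triacontanoate
Conditions: EDC·HCl, DMAP (cat.), CHCl3 (or CH2Cl2/THF), 40 °C, 12 h
Reagents that add atoms: none (EDC and DMAP are not incorporated; water is lost)
Why: Steglich-type carbodiimide esterification activates the acid as an O-acylisourea/acylpyridinium, which the only free OH (the primary alcohol of **2**) captures. The phenol is already masked and nothing chiral is formed.

Step 2
Reactants: **3** 4-(benzyloxy)phenethyl triacontanoate
Product: **4** 4-hydroxyphenethyl triacontanoate (target)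
Conditions: H2 (1 atm), 10% Pd/C, THF/EtOAc 1:1, 35 °C, 6 h
Reagents that add atoms: none (only hydrogen is added; toluene is the by-product)
Why: Pd-catalysed hydrogenolysis cleaves the benzylic C–O bond of the aryl benzyl ether selectively. The alkyl ester and the arene are untouched, and there are no stereocenters to scramble.

**Checks**
- Target: a C30 acyl chain, an ester O–CH2CH2 link, and a para-disubstituted phenol, which matches the SMILES.
- Atom balance, step 1: C30H60O2 + C15H16O2 → C45H74O3 + H2O.
- Atom balance, step 2: C45H74O3 + H2 → C38H68O3 + C7H8 (toluene). The product is the target.
- Functional groups: the ester survives EDC/DMAP and H2/Pd-C. The benzyl ether survives Step 1. No other functional groups are present.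
- Stereochemistry: the target has none.

**Compound list**
1 | triacontanoic acid | CCCCCCCCCCCCCCCCCCCCCCCCCCCCCC(=O)O | starting material
2 | 2-[4-(benzyloxy)phenyl]ethan-1-ol | OCCc1ccc(OCc2ccccc2)cc1 | starting material
3 | 4-(benzyloxy)phenethyl triacontanoate | CCCCCCCCCCCCCCCCCCCCCCCCCCCCCC(=O)OCCc1ccc(OCc2ccccc2)cc1 | intermediate
4 | 4-hydroxyphenethyl triacontanoate (Basalethanolide B) | CCCCCCCCCCCCCCCCCCCCCCCCCCCCCC(=O)OCCc1ccc(O)cc1 | target

**Total steps:** 2. **Longest linear sequence:** 2.

**Three steps most likely to fail**
1. **Step 1, coupling.** The C30 acid is poorly soluble, so conversion may be low and N-acylurea may form. Fallback: make the acid chloride (oxalyl chloride, cat. DMF, hot toluene), then add **2** with pyridine/DMAP at 60 °C.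
2. **Step 2, hydrogenolysis.** The waxy substrate may dissolve poorly or be slow on Pd/C, and traces of DMAP or urea can poison the catalyst. Fallback: change the protecting group to TBS (TBS-protected tyrosol ester) and remove it with TBAF/AcOH or HF·pyridine.
3. **Isolation and purification of the waxy C30 ester.** It is hard to separate from unreacted acid and is nearly insoluble in common solvents. Fallback: skip protection and use a chemoenzymatic route, with CAL-B (Novozym 435) esterifying tyrosol directly with **1** in hot toluene or 2-methyl-2-butanol. The lipase acylates only the primary OH, and the acid is removed by a basic wash.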